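Time separates the flasks south and west: they hold the same charge and differ in their time, 1.5 h against 3.0 h.

common to all: gas 5.6 mM (held)

|  | substrate | remark | time |
|---|---|---|---|
| green | 0.025 M | run made earlier |  |
| violet | 0.038 M | run made earlier |  |
| south | 0.050 M |  | 1.5 h |
| west | 0.050 M |  | 3.0 h |

| run | time / min | target / % | substrate / % | open intermediate / % |
|---|---|---|---|---|
| green | 15.0 | 0.4 | 41.2 | 41.7 |
| green | 30.0 | 1.3 | 18.0 | 56.2 |
| green | 50.0 | 7.2 | 6.9 | 60.5 |
| green | 60.0 | 10.3 | 4.4 | 60.6 |
| green | 80.0 | 16.3 | 2.8 | 58.2 |
| green | 90.0 | 19.9 | 2.8 | 55.9 |
| violet | 15.0 | 0.7 | 41.2 | 41.5 |
| violet | 30.0 | 1.7 | 18.0 | 56.3 |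
| violet | 50.0 | 5.9 | 6.8 | 61.4 |
| violet | 60.0 | 9.4 | 4.9 | 61.8 |
| violet | 80.0 | 12.8 | 2.2 | 60.6 |
| violet | 90.0 | 14.1 | 3.3 | 59.1 |

(each reading ± 0.5 percentage points)

- at the start none of the gas is in solution
- a reading of substrate is of its free form alone

- which of these there is most of at the end, counted by the substrate in it, south (open intermediate / target / substrate)
- which of these there is most of at the end, counted by the substrate in it, west (open intermediate / target / substrate)
- amount of the one of these that there is most of at the end, in percent of the substrate charged, south
- amount of the one of these that there is most of at the end, in percent of the substrate charged, west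

I build the flask one process at a time. With the main step alone, substrate becoming open intermediate, the green readings give a first-order fall of 0.0552 /min, and this puts nearly all of the charge into open intermediate by 1.5 h. The balance corrects that. At the last readings of green and violet, the charge not yet in target stands on average at 1.44 times the open intermediate, so some leftover substrate and an unseen store travel with it, and the main-step figure drops to 69.3% of what target leaves.

Then comes target, which lags and then climbs. From 50.0 min to 90.0 min, green makes 0.0794 mM/min and violet 0.0779 mM/min, at charges of 0.025 M and 0.038 M. I carry their mean, 0.0786 mM/min, as the target clock: the amount of target made per minute, the same at both charges, after a lag read back as 24.3 min. The balance gives the store, the clock gives [target], and I join them, both read from the later readings. For south I reckon 10.3% target and 62.1% open intermediate; for west I reckon 24.5% and 52.3%.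

The forecast names open intermediate for south at 61.5% (58% to 65%) and open intermediate for west at 52.5% (47% to 58%), and it reads target as “independent of charge, so this step is zero-order”. My figures differ from it by 0.63 percentage points and 0.18 points.

The flask gives open intermediate at 61.8% in south and open intermediate at 52.3% in west, with target at 13.1% and 29.8%.

    partner → second intermediate (k = 3.00 × 10⁻⁴ /s)
    substrate ⇌ dormant form (K = 3.40, k = 3.10 × 10⁻⁴ /s)
    gas ⇌ partner, rate k3*(csat - [partner]) (kL = 0.00630 /s)
    substrate → open intermediate (k = 7.00 × 10⁻⁴ /s)
    open intermediate + second intermediate → target (k = 0.0270 /M/s)

In west, target gains 0.0931 mM/min after 1.50 h, faster than the clock, and ends 5.3 points above my figure, while [open intermediate] agrees. In south at 1.50 h, second intermediate is made, each step taken net, 1.02 times as fast as it is used up, and open intermediate, the resting state, has a half-life of 3.8 h at that time by its step into target, longer than the run.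

For south left until 6.0 h, the clock gives 52.8% target and 32.7% open intermediate, so target leads. That flask computes to 61.7% target and 29.1% open intermediate, with target holding most.

(The runs were generated by integration with constants of no real substance; noise was put on by code.)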